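## Retrosynthetic overview
1. Target ⇒ bis-MOM ether by MOM removal ⇒ depsidone without the ring-B prenyl group, by aromatic Claisen rearrangement of the 1,1-dimethylallyl ether of the only free phenol (one open ortho carbon).
2. Seven-membered lactone (last ring formed) ⇒ carbodiimide closure of a hydroquinone acid; only the OH ortho to the ether oxygen can reach the carboxyl group.
3. Diaryl ether flanked on all four ortho positions ⇒ addition–elimination of a ring-A salicylaldehyde phenoxide on 6-bromo-2,2-dimethylchromene-5,8-dione, then CHO → CO2H and quinone → hydroquinone.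
4. Pyran ring (first ring formed) and key C–C bond (chromene C4–C4a) ⇒ intermolecular aldol-type condensation of 4-bromo-2,5-dimethoxyphenol with 3-methylbut-2-enal, then dehydration, oxa-6π closure and oxidative demethylation.
5. Ring A ⇒ phloroglucinol: bis-MOM ether, 1,1-dimethylallyl ether and Claisen rearrangement (symmetry gives one product), then ortho-specific formylation with formaldehyde.

Assumption: the SMILES holds no stereocentre and no stereogenic open-chain double bond, so the target is achiral and no enantiocontrol is needed.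

Conventions: ring A is the benzoyl ring and uses benzoic acid locants. Ring B is the chromene ring and uses chromene locants O1–C8a throughout. Prenyl is 3-methylbut-2-en-1-yl and MOM is CH2OCH3.

## Route

Step 1
Reactants: 1 2,5-dimethoxybenzaldehyde
Product: 2 4-bromo-2,5-dimethoxybenzaldehyde
Conditions: Br2 (1.1 equiv), AcOH, rt, 24 h; recrystallise from EtOH
Reagents that add atoms: bromine, BrBr
Why: Electrophilic aromatic bromination takes the least hindered activated site, ortho to the 5-methoxy group and para to the formyl group, and the crystalline 4-bromo isomer is purified by recrystallisation.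

Step 2
Reactants: 2 4-bromo-2,5-dimethoxybenzaldehyde
Product: 4 4-bromo-2,5-dimethoxyphenol, via aryl formate 3 (not isolated)
Conditions: mCPBA (1.3 equiv), CH2Cl2, 0 °C → rt; then K2CO3 (0.2 equiv), MeOH, rt
Reagents that add atoms: 3-chloroperoxybenzoic acid (mCPBA), O=C(OO)c1cccc(Cl)c1
Why: Baeyer–Villiger oxidation with migration of the electron-rich aryl group gives formate 3, which catalytic carbonate in methanol cleaves to the phenol by transesterification.

Step 3
Reactants: 4 4-bromo-2,5-dimethoxyphenol; 5 3-methylbut-2-enal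
Product: 8 6-bromo-5,8-dimethoxy-2,2-dimethyl-2H-chromene, via benzodioxaborinine 6 (not isolated), via ortho-quinone methide 7 (not isolated)
Conditions: 5 (1.5 equiv), PhB(OH)2 (1.0 equiv), AcOH (co-solvent), toluene, reflux, Dean–Stark, 16 h
Reagents that add atoms: none
Why: This key step is a boron-templated intermolecular aldol-type condensation (Nagata-type ortho-hydroxyalkylation) in which the phenol reacts as an aromatic enol through its only free ortho carbon with the aldehyde carbon of 5 to forge C4–C4a, after which 6 extrudes its boron unit on heating to give 7 and oxa-6π electrocyclisation closes the pyran, erasing the racemic stereocentre of 6.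

Step 4
Reactants: 8 6-bromo-5,8-dimethoxy-2,2-dimethyl-2H-chromene
Product: 9 6-bromo-2,2-dimethyl-2H-chromene-5,8-dione
Conditions: (NH4)2Ce(NO3)6 (2.5 equiv), MeCN/H2O (3:1), 0 °C, 20 min
Reagents that add atoms: water, O
Why: Oxidative demethylation of the para-dimethoxyarene (two one-electron oxidations, each followed by attack of water) gives the para-quinone, while the bromine atom and the tertiary pyran ether stay in place.

Step 5
Reactants: 10 phloroglucinol (benzene-1,3,5-triol)
Product: 11 3,5-bis(methoxymethoxy)phenol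
Conditions: MOMCl (2.0 equiv), i-Pr2NEt (2.2 equiv), DMF, 0 °C → rt; chromatography (mono- and tris-ethers set aside for recycling)
Reagents that add atoms: chloromethyl methyl ether (MOMCl), COCCl
Why: Statistical Williamson-type O-alkylation of the threefold symmetric triol gives the bis-ether as the main fraction at two equivalents of MOMCl, and it starts from a very cheap material.

Step 6
Reactants: 11 3,5-bis(methoxymethoxy)phenol; 12 3-chloro-3-methylbut-1-yne
Product: 13 1,3-bis(methoxymethoxy)-5-[(2-methylbut-3-yn-2-yl)oxy]benzene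
Conditions: 12 (1.3 equiv), DBU (1.5 equiv), CuCl2·2H2O (1 mol %), MeCN, 0 °C, Ar
Reagents that add atoms: none
Why: Copper-catalysed propargylic substitution forms the tertiary aryl propargyl ether at 0 °C, well below the temperature at which it would rearrange.

Step 7
Reactants: 13 1,3-bis(methoxymethoxy)-5-[(2-methylbut-3-yn-2-yl)oxy]benzene
Product: 14 1,3-bis(methoxymethoxy)-5-[(2-methylbut-3-en-2-yl)oxy]benzene
Conditions: H2 (1 atm), 5% Pd/CaCO3 poisoned with Pb(OAc)2, quinoline, EtOAc, rt; stop after 1 equiv H2
Reagents that add atoms: none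
Why: Lindlar-type semihydrogenation stops at the terminal alkene because the poisoned palladium surface reduces the alkyne far faster than any alkene.

Step 8
Reactants: 14 1,3-bis(methoxymethoxy)-5-[(2-methylbut-3-en-2-yl)oxy]benzene
Product: 16 3,5-bis(methoxymethoxy)-2-(3-methylbut-2-en-1-yl)phenol, via ortho-dienone 15 (not isolated)
Conditions: toluene, 110 °C, 3 h, base-washed glassware
Reagents that add atoms: none
Why: Aromatic Claisen rearrangement ([3,3]-sigmatropic) delivers the prenyl group with allylic inversion to an ortho carbon, the two ortho carbons being equivalent by symmetry, and dienone 15 with its transient racemic stereocentre tautomerises to the phenol.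

Step 9
Reactants: 16 3,5-bis(methoxymethoxy)-2-(3-methylbut-2-en-1-yl)phenol
Product: 18 2-hydroxy-4,6-bis(methoxymethoxy)-3-(3-methylbut-2-en-1-yl)benzaldehyde, via salicyl alcohol 17 (not isolated)
Conditions: MgCl2 (anhydrous, 2 equiv), Et3N (4 equiv), (CH2O)n (6 equiv), MeCN, reflux, 4 h; cold aq. citric acid work-up
Reagents that add atoms: formaldehyde (from paraformaldehyde), C=O
Why: In this Casnati–Skattebøl ortho-formylation the magnesium phenoxide adds through its only free ortho carbon to coordinated formaldehyde (aldol-type hydroxymethylation) and 17 is oxidised in the flask by hydride transfer to a second formaldehyde, so the carbon between the two MOM ethers is never touched.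

Step 10
Reactants: 18 2-hydroxy-4,6-bis(methoxymethoxy)-3-(3-methylbut-2-en-1-yl)benzaldehyde; 9 6-bromo-2,2-dimethyl-2H-chromene-5,8-dione
Product: 19 2-[(2,2-dimethyl-5,8-dioxo-5,8-dihydro-2H-chromen-6-yl)oxy]-4,6-bis(methoxymethoxy)-3-(3-methylbut-2-en-1-yl)benzaldehyde
Conditions: 9 (1.1 equiv), K2CO3 (1.5 equiv), dry DMF, 0 °C → rt, Ar
Reagents that add atoms: none
Why: This is an addition–elimination on the bromoquinone, where C6 is the β-carbon of the C8 enone (the carbonyl not deactivated by the pyran oxygen), so the phenoxide attacks ipso and bromide leaves, and the flat, highly electrophilic acceptor tolerates a phenoxide with both ortho positions filled where a copper Ullmann coupling would stall.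

Step 11
Reactants: 19 aryloxyquinone aldehyde
Product: 20 2-[(2,2-dimethyl-5,8-dioxo-5,8-dihydro-2H-chromen-6-yl)oxy]-4,6-bis(methoxymethoxy)-3-(3-methylbut-2-en-1-yl)benzoic acid
Conditions: NaClO2 (3 equiv), NaH2PO4 (4 equiv), 2-methylbut-2-ene (30 equiv), t-BuOH/THF/H2O, 0 °C → rt
Reagents that add atoms: sodium chlorite, [Na+].[O-]Cl=O
Why: Pinnick oxidation takes the hindered aldehyde to the acid at pH 4–5, where MOM ethers and the quinone survive, and the large excess of 2-methylbut-2-ene protects the prenyl and chromene double bonds from hypochlorous acid.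

Step 12
Reactants: 20 aryloxyquinone acid
Product: 21 2-[(5,8-dihydroxy-2,2-dimethyl-2H-chromen-6-yl)oxy]-4,6-bis(methoxymethoxy)-3-(3-methylbut-2-en-1-yl)benzoic acid
Conditions: Na2S2O4 (4 equiv), THF/H2O (1:1), rt, 15 min, Ar; extract (EtOAc), dry, use at once
Reagents that add atoms: none
Why: Dithionite reduces the quinone to the hydroquinone by a fast two-electron reduction and leaves alkenes, MOM ethers and the acid alone.

Step 13
Reactants: 21 hydroquinone acid
Product: 22 8-hydroxy depsidone bis-MOM ether (lactone of 21 through chromene O5; C7–H)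
Conditions: DCC (1.2 equiv), DMAP (0.1 equiv), CH2Cl2 (0.005 M), 0 °C → rt, Ar
Reagents that add atoms: none
Why: Steglich-type carbodiimide lactonisation closes the seven-membered dioxepinone on the 5-OH, the only hydroxyl ortho to the ether oxygen, since closure on the 8-OH would need a strained meta-bridged ring, and the nearly neutral medium excludes a Smiles rearrangement of the ether.

Step 14
Reactants: 22 8-hydroxy depsidone bis-MOM ether; 12 3-chloro-3-methylbut-1-yne
Product: 23 8-O-(2-methylbut-3-yn-2-yl) ether of 22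
Conditions: 12 (1.5 equiv), DBU (1.6 equiv), CuCl2·2H2O (2 mol %), MeCN, 0 °C, Ar
Reagents that add atoms: none
Why: The same copper-catalysed propargylic substitution as in step 6 etherifies the single free phenol, and non-nucleophilic DBU at 0 °C leaves the hindered aryl ester intact.

Step 15
Reactants: 23 8-O-(2-methylbut-3-yn-2-yl) ether of 22
Product: 24 8-O-(2-methylbut-3-en-2-yl) ether of 22
Conditions: H2 (1 atm), 5% Pd/CaCO3 poisoned with Pb(OAc)2, quinoline, EtOAc, rt; stop after 1 equiv H2
Reagents that add atoms: none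
Why: Lindlar-type semihydrogenation of the terminal alkyne is much faster than reduction of the trisubstituted prenyl alkene or the hindered chromene alkene.

Step 16
Reactants: 24 8-O-(2-methylbut-3-en-2-yl) ether of 22
Product: 26 7-prenyl-8-hydroxy depsidone bis-MOM ether, via ring-B dienone 25 (not isolated)
Conditions: xylenes, 130 °C, 3 h, Ar
Reagents that add atoms: none
Why: Aromatic Claisen rearrangement can end only at C7, because the other ortho carbon (C8a) carries the pyran oxygen, and it delivers the normal prenyl group by allylic inversion before dienone 25 with its transient racemic stereocentre re-aromatises.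

Step 17
Reactants: 26 7-prenyl-8-hydroxy depsidone bis-MOM ether
Product: 27 CNP0263700.0 (target)
Conditions: 3 M aq. HCl, THF, 40 °C; monitor by TLC and quench with NaHCO3 as soon as 26 is consumed
Reagents that add atoms: none
Why: Acid-catalysed acetal hydrolysis removes both aryl MOM ethers under conditions routinely survived by ortho-prenylphenols and 2,2-dimethylchromenes, and the ester is shielded from solvolysis because both positions ortho to its carbonyl are substituted.

## Compound list
1 | 2,5-dimethoxybenzaldehyde | COc1ccc(OC)c(C=O)c1 | starting material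
2 | 4-bromo-2,5-dimethoxybenzaldehyde | COc1cc(C=O)c(OC)cc1Br | intermediate
3 | 4-bromo-2,5-dimethoxyphenyl formate (not isolated) | COc1cc(OC=O)c(OC)cc1Br | intermediate
4 | 4-bromo-2,5-dimethoxyphenol | COc1cc(O)c(OC)cc1Br | intermediate
5 | 3-methylbut-2-enal | CC(C)=CC=O | starting material
6 | 6-bromo-5,8-dimethoxy-4-(2-methylprop-1-en-1-yl)-2-phenyl-4H-1,3,2-benzodioxaborinine (racemic, not isolated) | CC(C)=CC1OB(c2ccccc2)Oc2c(OC)cc(Br)c(OC)c21 | intermediate
7 | 4-bromo-2,5-dimethoxy-6-(3-methylbut-2-en-1-ylidene)cyclohexa-2,4-dien-1-one (not isolated) | O=C1C(OC)=CC(Br)=C(OC)C1=CC=C(C)C | intermediate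
8 | 6-bromo-5,8-dimethoxy-2,2-dimethyl-2H-chromene | CC1(C)C=Cc2c(OC)c(Br)cc(OC)c2O1 | intermediate
9 | 6-bromo-2,2-dimethyl-2H-chromene-5,8-dione | CC1(C)C=CC2=C(O1)C(=O)C=C(Br)C2=O | intermediate
10 | phloroglucinol | Oc1cc(O)cc(O)c1 | starting material
11 | 3,5-bis(methoxymethoxy)phenol | COCOc1cc(O)cc(OCOC)c1 | intermediate
12 | 3-chloro-3-methylbut-1-yne | C#CC(C)(C)Cl | starting material
13 | 1,3-bis(methoxymethoxy)-5-[(2-methylbut-3-yn-2-yl)oxy]benzene | C#CC(C)(C)Oc1cc(OCOC)cc(OCOC)c1 | intermediate
14 | 1,3-bis(methoxymethoxy)-5-[(2-methylbut-3-en-2-yl)oxy]benzene | C=CC(C)(C)Oc1cc(OCOC)cc(OCOC)c1 | intermediate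
15 | 3,5-bis(methoxymethoxy)-6-(3-methylbut-2-en-1-yl)cyclohexa-2,4-dien-1-one (racemic, not isolated) | O=C1C=C(OCOC)C=C(OCOC)C1CC=C(C)C | intermediate
16 | 3,5-bis(methoxymethoxy)-2-(3-methylbut-2-en-1-yl)phenol | CC(C)=CCc1c(O)cc(OCOC)cc1OCOC | intermediate
17 | 2-(hydroxymethyl)-3,5-bis(methoxymethoxy)-6-(3-methylbut-2-en-1-yl)phenol (not isolated) | CC(C)=CCc1c(O)c(CO)c(OCOC)cc1OCOC | intermediate
18 | 2-hydroxy-4,6-bis(methoxymethoxy)-3-(3-methylbut-2-en-1-yl)benzaldehyde | CC(C)=CCc1c(O)c(C=O)c(OCOC)cc1OCOC | intermediate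
19 | 2-[(2,2-dimethyl-5,8-dioxo-5,8-dihydro-2H-chromen-6-yl)oxy]-4,6-bis(methoxymethoxy)-3-(3-methylbut-2-en-1-yl)benzaldehyde | CC(C)=CCc1c(OC2=CC(=O)C3=C(C=CC(C)(C)O3)C2=O)c(C=O)c(OCOC)cc1OCOC | intermediate
20 | 2-[(2,2-dimethyl-5,8-dioxo-5,8-dihydro-2H-chromen-6-yl)oxy]-4,6-bis(methoxymethoxy)-3-(3-methylbut-2-en-1-yl)benzoic acid | CC(C)=CCc1c(OC2=CC(=O)C3=C(C=CC(C)(C)O3)C2=O)c(C(=O)O)c(OCOC)cc1OCOC | intermediate
21 | 2-[(5,8-dihydroxy-2,2-dimethyl-2H-chromen-6-yl)oxy]-4,6-bis(methoxymethoxy)-3-(3-methylbut-2-en-1-yl)benzoic acid | CC(C)=CCc1c(Oc2cc(O)c3OC(C)(C)C=Cc3c2O)c(C(=O)O)c(OCOC)cc1OCOC | intermediate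
22 | 8-hydroxy depsidone bis-MOM ether: dibenzo[b,e][1,4]dioxepin-11-one with ester bond ring-A C(=O)–O5 and ether bond ring-A C2–O–C6 of the chromene; ring A 3-prenyl-4,6-bis(OMOM); ring B 8-OH, 7-H | Oc1cc2Oc3c(CC=C(C)C)c(OCOC)cc(OCOC)c3C(=O)Oc2c2C=CC(C)(C)Oc12 | intermediate
23 | 8-O-(2-methylbut-3-yn-2-yl) ether of 22 | C#CC(C)(C)Oc1cc2Oc3c(CC=C(C)C)c(OCOC)cc(OCOC)c3C(=O)Oc2c2C=CC(C)(C)Oc12 | intermediate
24 | 8-O-(2-methylbut-3-en-2-yl) ether of 22 | C=CC(C)(C)Oc1cc2Oc3c(CC=C(C)C)c(OCOC)cc(OCOC)c3C(=O)Oc2c2C=CC(C)(C)Oc12 | intermediate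
25 | ring-B dienone: 8-oxo-7H-7-prenyl tautomer of 26 (racemic, not isolated) | O=C1C(CC=C(C)C)C2=C(C3=C1OC(C)(C)C=C3)OC(=O)c1c(O2)c(CC=C(C)C)c(OCOC)cc1OCOC | intermediate
26 | 7-prenyl-8-hydroxy depsidone bis-MOM ether (ring-A 4,6-di-O-MOM derivative of the target) | Oc1c(CC=C(C)C)c2Oc3c(CC=C(C)C)c(OCOC)cc(OCOC)c3C(=O)Oc2c2C=CC(C)(C)Oc12 | intermediate
27 | CNP0263700.0 (achiral) | CC(C)=CCc1c(O)c2c(c3c1Oc1c(CC=C(C)C)c(O)cc(O)c1C(=O)O3)C=CC(C)(C)O2 | target

## Step count and risks
Total step count: 17. Longest linear sequence: 13 steps (10 → 27, steps 5–17). The ring-B branch (steps 1–4) joins at step 10.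

**Step 10 (phenoxide plus bromoquinone).** The chelated phenoxide, with both ortho positions filled, may react through its para carbon or be too slow for the base-sensitive quinone. The fallback makes the ether at the arene oxidation level and forms the quinone afterwards. It sets out from 8 and 18 and comes back at 19. Bromine–lithium exchange on 8 (n-BuLi, THF, −78 °C), a B(OiPr)3 quench and mild aqueous work-up give (5,8-dimethoxy-2,2-dimethyl-2H-chromen-6-yl)boronic acid F1. Chan–Lam–Evans coupling of this acid with 18 (Cu(OAc)2, pyridine, 4 Å sieves, CH2Cl2, air, rt) is known to accept acidic phenols with both ortho positions substituted. It gives 2-[(5,8-dimethoxy-2,2-dimethyl-2H-chromen-6-yl)oxy]-4,6-bis(methoxymethoxy)-3-(3-methylbut-2-en-1-yl)benzaldehyde F2. Brief treatment with (NH4)2Ce(NO3)6 in MeCN/H2O at 0 °C then oxidises the most electron-rich ring, ring B, to quinone 19.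

**Step 13 (lactonisation of the air-sensitive hydroquinone acid).** Re-oxidation of 21, N-acylurea formation from the hindered acid or oligomerisation could erode the yield. The fallback activates the acid while ring B is still an air-stable quinone and lets reduction trigger ring closure. It sets out from 20 and comes back at 22. Acid 20 is treated with pentafluorophenol, DCC and catalytic DMAP (CH2Cl2, rt) to give the quinone pentafluorophenyl ester F3. Reduction with Na2S2O4 (THF/H2O, Ar) gives the hydroquinone pentafluorophenyl ester F4. Dilute i-Pr2NEt with catalytic DMAP in CH2Cl2 then closes F4 through its 5-OH to 22.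

**Step 14 (tertiary ether next to the pyran oxygen).** The crowded 8-OH may etherify poorly, or the tertiary ether may ionise. The fallback uses a primary allyl group and builds the prenyl terminus afterwards. It sets out from 22 and comes back at 26. Allyl bromide with K2CO3 in acetone gives the 8-O-allyl ether of depsidone 22 F5. Aromatic Claisen rearrangement (N,N-diethylaniline, 190 °C) again has only C7 open and gives the 7-allyl-8-hydroxy depsidone bis-MOM ether F6. Cross-metathesis with excess 2-methylbut-2-ene (second-generation Grubbs catalyst, (H2IMes)(PCy3)Cl2Ru=CHPh, CH2Cl2, 40 °C) converts the allyl group into prenyl and gives 26. Exchange at the ring-A prenyl group is degenerate, and the hindered chromene alkene does not take part.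

## Further compounds
F1 | step 10 | (5,8-dimethoxy-2,2-dimethyl-2H-chromen-6-yl)boronic acid | CC1(C)C=Cc2c(OC)c(B(O)O)cc(OC)c2O1
F2 | step 10 | 2-[(5,8-dimethoxy-2,2-dimethyl-2H-chromen-6-yl)oxy]-4,6-bis(methoxymethoxy)-3-(3-methylbut-2-en-1-yl)benzaldehyde | CC(C)=CCc1c(Oc2cc(OC)c3OC(C)(C)C=Cc3c2OC)c(C=O)c(OCOC)cc1OCOC
F3 | step 13 | quinone pentafluorophenyl ester | CC(C)=CCc1c(OC2=CC(=O)C3=C(C=CC(C)(C)O3)C2=O)c(C(=O)Oc2c(F)c(F)c(F)c(F)c2F)c(OCOC)cc1OCOC
F4 | step 13 | hydroquinone pentafluorophenyl ester | CC(C)=CCc1c(Oc2cc(O)c3OC(C)(C)C=Cc3c2O)c(C(=O)Oc2c(F)c(F)c(F)c(F)c2F)c(OCOC)cc1OCOC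
F5 | step 14 | 8-O-allyl ether of depsidone 22 | C=CCOc1cc2Oc3c(CC=C(C)C)c(OCOC)cc(OCOC)c3C(=O)Oc2c2C=CC(C)(C)Oc12
F6 | step 14 | 7-allyl-8-hydroxy depsidone bis-MOM ether | Oc1c(CC=C)c2Oc3c(CC=C(C)C)c(OCOC)cc(OCOC)c3C(=O)Oc2c2C=CC(C)(C)Oc12
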